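Everything rests on building ring C last. A [4+2] cycloaddition of a benzofuran-2-yl propiolate with the bis(silyl) dienol ether of methyl acetoacetate forms C4–C5 and C3a–C7a. After loss of methanol it delivers the complete resorcinol in one operation. The step exploits the 1,2,3,5-pattern of ring C: the carbon substituent at C3a is flanked by the aryl group at C4 and the oxygen at C7a, and the C6 hydroxyl stands para to C3a. The precursor is a 7-geranyl-6-silyloxybenzofuran with a C2 alkynoate, made as the more electrophilic 2,2,2-trifluoroethyl ester. The ester carbon becomes C3 of ring D. (S)-C2 follows from an Evans glycolate alkylation and an invertive Mitsunobu closure.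

Key step: step 8

Locants: rings A and B are the benzene and furan rings of the 2-arylbenzofuran. Rings C and D are the benzene and dihydrofuran rings of the 2,3-dihydrobenzofuran, numbered O1, C2, C3, C3a, C4–C7, C7a. Geranyl = (2E)-3,7-dimethylocta-2,6-dien-1-yl, TIPS = triisopropylsilyl, TBS = tert-butyldimethylsilyl.

Assumption: the stereocentre written in the SMILES is C2 of ring D and reads as S (O1 > CMe2OH > C3 > H). Reagents named without a number are bought.

Step 1
Reactants: 1 2,4-dihydroxybenzaldehyde; 2 geranyl bromide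
Product: 3 3-geranyl-2,4-dihydroxybenzaldehyde
Conditions: KOH (1.1 equiv), MeOH, 0 °C to rt
Reagents that add atoms: none
Why: C-Alkylation of an ambident resorcinol monoanion (SN2 at the primary allylic bromide, so the E alkene is retained): in a protic solvent the hydrogen-bonded oxygen atoms are poor nucleophiles and C3, activated by both of them, takes the geranyl group, while O-alkylated and C5 isomers are removed by chromatography.

Step 2
Reactants: 3 3-geranyl-2,4-dihydroxybenzaldehyde
Product: 4 3-geranyl-2-hydroxy-4-(TIPS-oxy)benzaldehyde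
Conditions: iPr3SiCl, imidazole, DMF, 0 °C to rt
Reagents that add atoms: triisopropylsilyl chloride, CC(C)[Si](Cl)(C(C)C)C(C)C
Why: Chemoselective silyl ether formation: the C2 hydroxyl is locked in a hydrogen bond to the aldehyde and flanked on both sides, so only the C4 hydroxyl reacts, and the bulky TIPS group is chosen because it has to outlast carbonate, lithium amides, heat and hydride.

Step 3
Reactants: 4 3-geranyl-2-hydroxy-4-(TIPS-oxy)benzaldehyde; 5 chloroacetone
Product: 7 2-acetyl-7-geranyl-6-(TIPS-oxy)benzofuran, via aryloxyacetone 6 (not isolated)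
Conditions: K2CO3, KI (cat.), dry MeCN, 70 °C
Reagents that add atoms: none
Why: Rap–Stoermer benzofuran synthesis: Williamson etherification gives 6, whose OCH2 group, acidified by the ketone, closes ring B by intramolecular aldol condensation with the aldehyde, and the mild anhydrous carbonate conditions spare the hindered aryl TIPS ether.

Step 4
Reactants: 7 2-acetyl-7-geranyl-6-(TIPS-oxy)benzofuran
Product: 9 2-ethynyl-7-geranyl-6-(TIPS-oxy)benzofuran, via enol phosphate 8 (not isolated)
Conditions: LiN(iPr)2 (1.1 equiv), THF, −78 °C; ClP(O)(OEt)2, −78 °C to rt; LiN(iPr)2 (2.3 equiv), −78 °C to rt; H2O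
Reagents that add atoms: diethyl chlorophosphate, CCOP(=O)(Cl)OCC (atoms found in 8 only)
Why: Methyl ketone to terminal alkyne by enol phosphate elimination: kinetic enolisation and O-phosphorylation give 8, from which excess amide base removes diethyl phosphate by E2 elimination, and neither the TIPS ether nor the weakly acidic ArCH2–CH= position reacts at these temperatures.

Step 5
Reactants: 9 2-ethynyl-7-geranyl-6-(TIPS-oxy)benzofuran
Product: 10 2,2,2-trifluoroethyl 3-[7-geranyl-6-(TIPS-oxy)benzofuran-2-yl]prop-2-ynoate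
Conditions: n-BuLi (1.05 equiv), THF, −78 °C; transferred into ClCO2CH2CF3 (3 equiv), THF, −78 °C
Reagents that add atoms: 2,2,2-trifluoroethyl chloroformate, O=C(Cl)OCC(F)(F)F
Why: Deprotonation of the terminal alkyne and C-acylation with a chloroformate, the standard alkynoate synthesis; inverse addition to excess chloroformate keeps a second alkynyl anion away from the activated ester, and the trifluoroethyl group is chosen because it lowers the LUMO of the dienophile and later eases hydride reduction.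

Step 6
Reactants: 11 methyl acetoacetate
Product: 12 methyl 3-(trimethylsilyloxy)but-2-enoate (E/Z mixture)
Conditions: Me3SiCl, Et3N, hexane, rt
Reagents that add atoms: chlorotrimethylsilane, C[Si](C)(C)Cl
Why: Soft enolisation and O-silylation of a β-keto ester (silyl enol ether formation), driven by precipitation of the ammonium salt.

Step 7
Reactants: 12 methyl 3-(trimethylsilyloxy)but-2-enoate
Product: 13 1-methoxy-1,3-bis(trimethylsilyloxy)buta-1,3-diene
Conditions: LiN(iPr)2, THF, −78 °C; Me3SiCl, −78 to 0 °C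
Reagents that add atoms: chlorotrimethylsilane, C[Si](C)(C)Cl
Why: Kinetic γ-deprotonation of the vinylogous ester and O-silylation of the extended enolate (silyl ketene acetal formation) give the 1,3-dioxygenated diene, which is moisture-sensitive and is used directly after filtration and concentration.

Step 8
Reactants: 10 2,2,2-trifluoroethyl 3-[7-geranyl-6-(TIPS-oxy)benzofuran-2-yl]prop-2-ynoate; 13 1-methoxy-1,3-bis(trimethylsilyloxy)buta-1,3-diene
Product: 15 2,2,2-trifluoroethyl 2-[7-geranyl-6-(TIPS-oxy)benzofuran-2-yl]-4,6-dihydroxybenzoate, via cyclohexadiene cycloadduct 14 (not isolated)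
Conditions: 13 (4 equiv, in portions), neat, sealed tube, Ar, 120 °C; then THF, 1 M aq HCl, 0 °C
Reagents that add atoms: none
Why: This is a thermal normal-electron-demand Diels–Alder reaction followed by aromatisation, the known route from 1-alkoxy-1,3-bis(silyloxy)butadienes and acetylenic esters to 2,4-dihydroxybenzoates. Ring C closes by an intermolecular, concerted but strongly asynchronous [4+2] cycloaddition in which the unsubstituted CH2 terminus of 13, which carries the largest HOMO coefficient, bonds first to the alkyne carbon bearing the benzofuran (C4–C5), and the ketene acetal carbon then bonds to the ester-bearing carbon (C3a–C7a). Cycloadduct 14 holds a mixed ketal at C7a and a CH2 group at C5, so mild acid strips both Me3Si groups and methanol and the ring becomes aromatic; no stereocentre survives, so the geometry of the ketene acetal does not matter. Only regioselectivity is needed, and the polarisation of the ynoate secures it: C4 is its β-carbon, so the ester ends at C3a between the aryl group and the C7a hydroxyl, with the C6 hydroxyl para to it. The weak point is rate, because the 6-silyloxybenzofuran pushes electron density into the triple bond; the trifluoroethyl ester counteracts this, and the diene is used neat, in excess and in portions because it decays by silyl migration and hydrolysis at this temperature. The isolated trisubstituted alkenes of the geranyl chain and the hindered TIPS ether are inert to heat and to the brief cold acid treatment.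

Step 9
Reactants: 15 2,2,2-trifluoroethyl 2-[7-geranyl-6-(TIPS-oxy)benzofuran-2-yl]-4,6-dihydroxybenzoate
Product: 16 2,2,2-trifluoroethyl 2-[7-geranyl-6-(TIPS-oxy)benzofuran-2-yl]-4,6-bis(TBS-oxy)benzoate
Conditions: tBuMe2SiCl (3 equiv), imidazole, 4-(dimethylamino)pyridine (cat.), DMF, rt to 40 °C
Reagents that add atoms: tert-butyldimethylsilyl chloride, CC(C)(C)[Si](C)(C)Cl
Why: Silyl ether formation on both phenols, the hydrogen-bonded C7a hydroxyl needing the nucleophilic catalyst; both must be masked because a free ortho or para hydroxyl would turn the later benzylic bromide into a quinone methide.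

Step 10
Reactants: 16 2,2,2-trifluoroethyl 2-[7-geranyl-6-(TIPS-oxy)benzofuran-2-yl]-4,6-bis(TBS-oxy)benzoate
Product: 17 {2-[7-geranyl-6-(TIPS-oxy)benzofuran-2-yl]-4,6-bis(TBS-oxy)phenyl}methanol
Conditions: iBu2AlH (3 equiv), CH2Cl2, −78 to 0 °C; aq potassium sodium tartrate
Reagents that add atoms: none
Why: Hydride reduction of an ester to the primary alcohol: the good trifluoroethoxide leaving group offsets the hindrance of the doubly ortho-substituted benzoate, iBu2AlH leaves aryl silyl ethers and alkenes alone, and the weakly nucleophilic aluminium alkoxide does not trigger silyl migration from the C7a oxygen.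

Step 11
Reactants: 17 {2-[7-geranyl-6-(TIPS-oxy)benzofuran-2-yl]-4,6-bis(TBS-oxy)phenyl}methanol
Product: 18 2-[2-(bromomethyl)-3,5-bis(TBS-oxy)phenyl]-7-geranyl-6-(TIPS-oxy)benzofuran
Conditions: CBr4, PPh3, CH2Cl2, 0 °C; used at once
Reagents that add atoms: carbon tetrabromide, BrC(Br)(Br)Br
Why: Appel bromination converts the benzylic alcohol under neutral conditions, without acid that could ionise the electron-rich benzylic position or touch the geranyl chain.

Step 12
Reactants: 19 (TBS-oxy)acetic acid; 20 (S)-4-benzyloxazolidin-2-one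
Product: 22 (S)-4-benzyl-3-[(TBS-oxy)acetyl]oxazolidin-2-one, via mixed pivalic anhydride 21 (not isolated)
Conditions: Me3CCOCl, Et3N, THF, −20 to 0 °C; then LiCl, 20, rt
Reagents that add atoms: pivaloyl chloride, CC(C)(C)C(=O)Cl (atoms found in 21 only)
Why: N-Acylation of the oxazolidinone auxiliary through mixed anhydride 21, in which LiCl and Et3N activate the carbamate NH so that no strong base is needed and attack occurs at the less hindered glycolyl carbonyl.

Step 13
Reactants: 18 2-[2-(bromomethyl)-3,5-bis(TBS-oxy)phenyl]-7-geranyl-6-(TIPS-oxy)benzofuran; 22 (S)-4-benzyl-3-[(TBS-oxy)acetyl]oxazolidin-2-one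
Product: 24 (S)-4-benzyl-3-{(2R)-2-(TBS-oxy)-3-[2-(7-geranyl-6-(TIPS-oxy)benzofuran-2-yl)-4,6-bis(TBS-oxy)phenyl]propanoyl}oxazolidin-2-one, via sodium enolate 23 (not isolated)
Conditions: 22 (2 equiv), NaN(SiMe3)2, THF, −78 °C; then 18, −78 to −40 °C
Reagents that add atoms: sodium bis(trimethylsilyl)amide, C[Si](C)(C)[N-][Si](C)(C)C.[Na+] (sodium found in 23 only)
Why: Evans asymmetric alkylation of a glycolate imide: the sodium-chelated (Z)-enolate 23 is shielded on one face by the benzyl group of the (S)-auxiliary, so the SN2 reaction with the reactive benzylic bromide takes place on the opposite face and sets the new stereocentre (the later C2) as R.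

Step 14
Reactants: 24 the alkylated imide
Product: 25 methyl (2R)-2-(TBS-oxy)-3-{2-[7-geranyl-6-(TIPS-oxy)benzofuran-2-yl]-4,6-dihydroxyphenyl}propanoate
Conditions: K2CO3, MeOH/THF, 0 °C to rt; pH 7 buffer
Reagents that add atoms: methanol, CO
Why: Carbonate-catalysed methanolysis (transesterification of the N-acyl oxazolidinone and solvolysis of the two aryl TBS ethers), which spares the alkyl silyl ether, the hindered aryl TIPS ether and the weakly acidic α-silyloxy stereocentre and returns the auxiliary.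

Step 15
Reactants: 25 methyl (2R)-2-(TBS-oxy)-3-{2-[7-geranyl-6-(TIPS-oxy)benzofuran-2-yl]-4,6-dihydroxyphenyl}propanoate
Product: 26 methyl (2R)-3-[2-(7-geranyl-6-hydroxybenzofuran-2-yl)-4,6-dihydroxyphenyl]-2-hydroxypropanoate
Conditions: Bu4NF, AcOH (1:1, 3 equiv each), THF, 0 °C to rt
Reagents that add atoms: none
Why: Fluoride-mediated desilylation; acetic acid buffers the phenoxides and the alkoxide so that the α-hydroxy ester neither epimerises nor lactonises onto the C7a hydroxyl, and the product is taken on without storage.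

Step 16
Reactants: 26 methyl (2R)-3-[2-(7-geranyl-6-hydroxybenzofuran-2-yl)-4,6-dihydroxyphenyl]-2-hydroxypropanoate
Product: 27 methyl (2S)-4-(7-geranyl-6-hydroxybenzofuran-2-yl)-6-hydroxy-2,3-dihydrobenzofuran-2-carboxylate
Conditions: PPh3, DIAD, THF (0.01 M), 0 °C to rt
Reagents that add atoms: none
Why: Intramolecular Mitsunobu etherification: the activated secondary α-hydroxy ester is displaced by the neighbouring C7a hydroxyl in a 5-exo-tet SN2 reaction with clean inversion (R to S), and high dilution keeps the two remote phenols, which cannot reach the centre, from reacting between molecules.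

Step 17
Reactants: 27 methyl (2S)-4-(7-geranyl-6-hydroxybenzofuran-2-yl)-6-hydroxy-2,3-dihydrobenzofuran-2-carboxylate
Product: 28 (2S)-4-(7-geranyl-6-hydroxybenzofuran-2-yl)-2-(2-hydroxypropan-2-yl)-2,3-dihydrobenzofuran-6-ol (target)
Conditions: MeMgBr (8 equiv), THF, −20 °C to rt; aq NH4Cl
Reagents that add atoms: methylmagnesium bromide, C[Mg]Br
Why: Double Grignard addition to the ester after deprotonation of the two phenols (hence the excess); carbonyl addition outruns α-deprotonation at low temperature, C2 is not a reacting centre and stays S, and the alkenes are inert.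

Compound list
1 | 2,4-dihydroxybenzaldehyde | O=Cc1ccc(O)cc1O | starting material
2 | geranyl bromide | CC(C)=CCC/C(C)=C/CBr | starting material
3 | 3-geranyl-2,4-dihydroxybenzaldehyde | CC(C)=CCC/C(C)=C/Cc1c(O)ccc(C=O)c1O | intermediate
4 | 3-geranyl-2-hydroxy-4-(TIPS-oxy)benzaldehyde | CC(C)=CCC/C(C)=C/Cc1c(O[Si](C(C)C)(C(C)C)C(C)C)ccc(C=O)c1O | intermediate
5 | chloroacetone | CC(=O)CCl | starting material
6 | 3-geranyl-2-(2-oxopropoxy)-4-(TIPS-oxy)benzaldehyde | CC(C)=CCC/C(C)=C/Cc1c(O[Si](C(C)C)(C(C)C)C(C)C)ccc(C=O)c1OCC(C)=O | intermediate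
7 | 2-acetyl-7-geranyl-6-(TIPS-oxy)benzofuran | CC(C)=CCC/C(C)=C/Cc1c(O[Si](C(C)C)(C(C)C)C(C)C)ccc2cc(C(C)=O)oc12 | intermediate
8 | diethyl 1-[7-geranyl-6-(TIPS-oxy)benzofuran-2-yl]ethenyl phosphate | CC(C)=CCC/C(C)=C/Cc1c(O[Si](C(C)C)(C(C)C)C(C)C)ccc2cc(C(=C)OP(=O)(OCC)OCC)oc12 | intermediate
9 | 2-ethynyl-7-geranyl-6-(TIPS-oxy)benzofuran | CC(C)=CCC/C(C)=C/Cc1c(O[Si](C(C)C)(C(C)C)C(C)C)ccc2cc(C#C)oc12 | intermediate
10 | 2,2,2-trifluoroethyl 3-[7-geranyl-6-(TIPS-oxy)benzofuran-2-yl]prop-2-ynoate | CC(C)=CCC/C(C)=C/Cc1c(O[Si](C(C)C)(C(C)C)C(C)C)ccc2cc(C#CC(=O)OCC(F)(F)F)oc12 | intermediate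
11 | methyl acetoacetate | COC(=O)CC(C)=O | starting material
12 | methyl 3-(trimethylsilyloxy)but-2-enoate (E/Z mixture) | COC(=O)C=C(C)O[Si](C)(C)C | intermediate
13 | 1-methoxy-1,3-bis(trimethylsilyloxy)buta-1,3-diene | COC(O[Si](C)(C)C)=CC(=C)O[Si](C)(C)C | intermediate
14 | 2,2,2-trifluoroethyl 2-[7-geranyl-6-(TIPS-oxy)benzofuran-2-yl]-6-methoxy-4,6-bis(trimethylsilyloxy)cyclohexa-1,4-diene-1-carboxylate (racemic) | CC(C)=CCC/C(C)=C/Cc1c(O[Si](C(C)C)(C(C)C)C(C)C)ccc2cc(C3=C(C(=O)OCC(F)(F)F)C(OC)(O[Si](C)(C)C)C=C(O[Si](C)(C)C)C3)oc12 | intermediate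
15 | 2,2,2-trifluoroethyl 2-[7-geranyl-6-(TIPS-oxy)benzofuran-2-yl]-4,6-dihydroxybenzoate | CC(C)=CCC/C(C)=C/Cc1c(O[Si](C(C)C)(C(C)C)C(C)C)ccc2cc(-c3cc(O)cc(O)c3C(=O)OCC(F)(F)F)oc12 | intermediate
16 | 2,2,2-trifluoroethyl 2-[7-geranyl-6-(TIPS-oxy)benzofuran-2-yl]-4,6-bis(TBS-oxy)benzoate | CC(C)=CCC/C(C)=C/Cc1c(O[Si](C(C)C)(C(C)C)C(C)C)ccc2cc(-c3cc(O[Si](C)(C)C(C)(C)C)cc(O[Si](C)(C)C(C)(C)C)c3C(=O)OCC(F)(F)F)oc12 | intermediate
17 | {2-[7-geranyl-6-(TIPS-oxy)benzofuran-2-yl]-4,6-bis(TBS-oxy)phenyl}methanol | CC(C)=CCC/C(C)=C/Cc1c(O[Si](C(C)C)(C(C)C)C(C)C)ccc2cc(-c3cc(O[Si](C)(C)C(C)(C)C)cc(O[Si](C)(C)C(C)(C)C)c3CO)oc12 | intermediate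
18 | 2-[2-(bromomethyl)-3,5-bis(TBS-oxy)phenyl]-7-geranyl-6-(TIPS-oxy)benzofuran | CC(C)=CCC/C(C)=C/Cc1c(O[Si](C(C)C)(C(C)C)C(C)C)ccc2cc(-c3cc(O[Si](C)(C)C(C)(C)C)cc(O[Si](C)(C)C(C)(C)C)c3CBr)oc12 | intermediate
19 | (TBS-oxy)acetic acid | CC(C)(C)[Si](C)(C)OCC(=O)O | starting material
20 | (S)-4-benzyloxazolidin-2-one | O=C1N[C@@H](Cc2ccccc2)CO1 | starting material
21 | (TBS-oxy)acetic pivalic anhydride | CC(C)(C)[Si](C)(C)OCC(=O)OC(=O)C(C)(C)C | intermediate
22 | (S)-4-benzyl-3-[(TBS-oxy)acetyl]oxazolidin-2-one | CC(C)(C)[Si](C)(C)OCC(=O)N1[C@@H](Cc2ccccc2)COC1=O | intermediate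
23 | sodium (Z)-enolate of 22 | [Na+].[O-]/C(=C\O[Si](C)(C)C(C)(C)C)N1[C@@H](Cc2ccccc2)COC1=O | intermediate
24 | (S)-4-benzyl-3-{(2R)-2-(TBS-oxy)-3-[2-(7-geranyl-6-(TIPS-oxy)benzofuran-2-yl)-4,6-bis(TBS-oxy)phenyl]propanoyl}oxazolidin-2-one | CC(C)=CCC/C(C)=C/Cc1c(O[Si](C(C)C)(C(C)C)C(C)C)ccc2cc(-c3cc(O[Si](C)(C)C(C)(C)C)cc(O[Si](C)(C)C(C)(C)C)c3C[C@@H](O[Si](C)(C)C(C)(C)C)C(=O)N3[C@@H](Cc4ccccc4)COC3=O)oc12 | intermediate
25 | methyl (2R)-2-(TBS-oxy)-3-{2-[7-geranyl-6-(TIPS-oxy)benzofuran-2-yl]-4,6-dihydroxyphenyl}propanoate | CC(C)=CCC/C(C)=C/Cc1c(O[Si](C(C)C)(C(C)C)C(C)C)ccc2cc(-c3cc(O)cc(O)c3C[C@@H](O[Si](C)(C)C(C)(C)C)C(=O)OC)oc12 | intermediate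
26 | methyl (2R)-3-[2-(7-geranyl-6-hydroxybenzofuran-2-yl)-4,6-dihydroxyphenyl]-2-hydroxypropanoate | CC(C)=CCC/C(C)=C/Cc1c(O)ccc2cc(-c3cc(O)cc(O)c3C[C@@H](O)C(=O)OC)oc12 | intermediate
27 | methyl (2S)-4-(7-geranyl-6-hydroxybenzofuran-2-yl)-6-hydroxy-2,3-dihydrobenzofuran-2-carboxylate | CC(C)=CCC/C(C)=C/Cc1c(O)ccc2cc(-c3cc(O)cc4c3C[C@@H](C(=O)OC)O4)oc12 | intermediate
28 | (2S)-4-(7-geranyl-6-hydroxybenzofuran-2-yl)-2-(2-hydroxypropan-2-yl)-2,3-dihydrobenzofuran-6-ol | CC(C)=CCC/C(C)=C/Cc1c(O)ccc2cc(-c3cc(O)cc4c3C[C@@H](C(C)(C)O)O4)oc12 | target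

Total step count: 17. Longest linear sequence: 14 steps (1–5, 8–11, 13–17).

Steps most likely to fail

1. Step 8. The cycloaddition onto the donor-substituted β-aryl ynoate may be slower than the thermal decay of the diene (silyl migration, hydrolysis), so that conversion stalls.
   - The fallback sets out from 4 and returns at 15. It makes ring C by a biomimetic polyketide aldol aromatisation instead of a cycloaddition.
   - Aldehyde 4 and ethyl bromoacetate (K2CO3, DMF, 80 °C) give ethyl 7-geranyl-6-(TIPS-oxy)benzofuran-2-carboxylate F1. MeNH(OMe)·HCl and iPrMgCl turn this into the N-methoxy-N-methylamide F2.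
   - 2,2,6-Trimethyl-4H-1,3-dioxin-4-one is C-acetylated (LiN(SiMe3)2, acetyl chloride) to 2,2-dimethyl-6-(2-oxopropyl)-4H-1,3-dioxin-4-one F3. Its dianion (LiN(iPr)2, 2 equiv) is acylated by F2 to the diketo-dioxinone F4.
   - Heating F4 with CF3CH2OH in toluene (110 °C) expels acetone and gives the trifluoroethyl 7-aryl-3,5,7-trioxoheptanoate F5.
   - Cs2CO3 followed by mild acid brings about the aldol condensation of the C2 methylene with the aryl ketone and the dehydration to 15.

2. Step 13. Three processes threaten it: ionisation or early loss of the ortho silyl group in the electron-rich, doubly ortho-substituted benzylic bromide, decomposition of the glycolate enolate before it is alkylated, and, further on, lactonisation of the free phenol onto the ester before the Mitsunobu closure.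
   - The fallback sets out from 18 and 11 and returns at 27, so it also bypasses steps 14–16. The stereocentre is set in the C–O bond formation.
   - Bromide 18 alkylates 11 (NaH, THF) to methyl 2-acetyl-3-{2-[7-geranyl-6-(TIPS-oxy)benzofuran-2-yl]-4,6-bis(TBS-oxy)phenyl}propanoate F6.
   - Deacylating Regitz diazo transfer (4-acetamidobenzenesulfonyl azide, DBU, MeCN) gives the silylated α-diazo ester F7, and Bu4NF/AcOH frees the phenols to give the α-diazo ester F8.
   - A copper-catalysed enantioselective intramolecular phenolic O–H insertion (Cu(MeCN)4PF6, chiral spiro bis(oxazoline) ligand, NaB[3,5-(CF3)2C6H3]4, CH2Cl2) is a known entry to 2,3-dihydrobenzofuran-2-carboxylates and closes ring D to 27. The ligand enantiomer is chosen for the S product.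

3. Step 1. O-alkylation, attack at C5 and double alkylation compete with C3-alkylation.
   - The fallback sets out from 2 and returns at 3. It fixes the position by directed ortho-metalation.
   - 1,3-Bis(methoxymethoxy)benzene is lithiated between the two oxygens (n-BuLi, THF, 0 °C) and alkylated with 2 (CuBr·SMe2 cat.) to 2-geranyl-1,3-bis(methoxymethoxy)benzene F9.
   - A second lithiation ortho to an acetal oxygen (n-BuLi, TMEDA) and a DMF quench give 3-geranyl-2,4-bis(methoxymethoxy)benzaldehyde F10.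
   - Brief treatment with dilute HCl in MeOH at rt removes both acetals and gives 3.

Further compounds
F1 | step 8 | ethyl 7-geranyl-6-(TIPS-oxy)benzofuran-2-carboxylate | CC(C)=CCC/C(C)=C/Cc1c(O[Si](C(C)C)(C(C)C)C(C)C)ccc2cc(C(=O)OCC)oc12
F2 | step 8 | 7-geranyl-N-methoxy-N-methyl-6-(TIPS-oxy)benzofuran-2-carboxamide | CC(C)=CCC/C(C)=C/Cc1c(O[Si](C(C)C)(C(C)C)C(C)C)ccc2cc(C(=O)N(C)OC)oc12
F3 | step 8 | 2,2-dimethyl-6-(2-oxopropyl)-4H-1,3-dioxin-4-one | CC(=O)CC1=CC(=O)OC(C)(C)O1
F4 | step 8 | 6-{4-[7-geranyl-6-(TIPS-oxy)benzofuran-2-yl]-2,4-dioxobutyl}-2,2-dimethyl-4H-1,3-dioxin-4-one | CC(C)=CCC/C(C)=C/Cc1c(O[Si](C(C)C)(C(C)C)C(C)C)ccc2cc(C(=O)CC(=O)CC3=CC(=O)OC(C)(C)O3)oc12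
F5 | step 8 | 2,2,2-trifluoroethyl 7-[7-geranyl-6-(TIPS-oxy)benzofuran-2-yl]-3,5,7-trioxoheptanoate | CC(C)=CCC/C(C)=C/Cc1c(O[Si](C(C)C)(C(C)C)C(C)C)ccc2cc(C(=O)CC(=O)CC(=O)CC(=O)OCC(F)(F)F)oc12
F6 | step 13 | methyl 2-acetyl-3-{2-[7-geranyl-6-(TIPS-oxy)benzofuran-2-yl]-4,6-bis(TBS-oxy)phenyl}propanoate (racemic) | CC(C)=CCC/C(C)=C/Cc1c(O[Si](C(C)C)(C(C)C)C(C)C)ccc2cc(-c3cc(O[Si](C)(C)C(C)(C)C)cc(O[Si](C)(C)C(C)(C)C)c3CC(C(C)=O)C(=O)OC)oc12
F7 | step 13 | methyl 2-diazo-3-{2-[7-geranyl-6-(TIPS-oxy)benzofuran-2-yl]-4,6-bis(TBS-oxy)phenyl}propanoate | CC(C)=CCC/C(C)=C/Cc1c(O[Si](C(C)C)(C(C)C)C(C)C)ccc2cc(-c3cc(O[Si](C)(C)C(C)(C)C)cc(O[Si](C)(C)C(C)(C)C)c3CC(=[N+]=[N-])C(=O)OC)oc12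
F8 | step 13 | methyl 2-diazo-3-[2-(7-geranyl-6-hydroxybenzofuran-2-yl)-4,6-dihydroxyphenyl]propanoate | CC(C)=CCC/C(C)=C/Cc1c(O)ccc2cc(-c3cc(O)cc(O)c3CC(=[N+]=[N-])C(=O)OC)oc12
F9 | step 1 | 2-geranyl-1,3-bis(methoxymethoxy)benzene | CC(C)=CCC/C(C)=C/Cc1c(OCOC)cccc1OCOC
F10 | step 1 | 3-geranyl-2,4-bis(methoxymethoxy)benzaldehyde | CC(C)=CCC/C(C)=C/Cc1c(OCOC)ccc(C=O)c1OCOC
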